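Target cannot go on rising in a flask where it is used up as fast as it is made. Two rates meet at that crossing: the first step, a·A·N, and the over-reaction, b·T·N, where A, T and N are free electrophile, dissolved target and free nucleophile, and a and b are rate constants.

| flask | electrophile | nucleophile | remark | time |
|---|---|---|---|---|
| birch | 0.60 M | 0.56 M | run made earlier |  |
| alder | 0.60 M | 0.76 M | run made earlier |  |
| elm | 0.60 M | 0.73 M | run made earlier |  |
| Thursday's | 0.60 M | 0.720 M |  | 1.0 h |
| Monday's | 0.60 M | 0.940 M |  | 1.0 h |

| run | time / min | electrophile / % | target / % |
|---|---|---|---|
| birch | 12.0 | 82.3 | 14.4 |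
| birch | 25.0 | 72.8 | 17.9 |
| birch | 40.0 | 67.1 | 19.5 |
| birch | 50.0 | 65.6 | 18.9 |
| birch | 60.0 | 64.2 | 20.6 |
| alder | 5.00 | 87.4 | 10.2 |
| alder | 15.0 | 72.7 | 17.5 |
| alder | 30.0 | 62.9 | 20.1 |
| alder | 40.0 | 57.9 | 20.5 |
| alder | 60.0 | 54.7 | 20.6 |
| elm | 5.00 | 88.3 | 10.2 |
| elm | 15.0 | 73.2 | 17.0 |
| elm | 30.0 | 63.5 | 19.3 |
| elm | 40.0 | 60.3 | 20.2 |
| elm | 60.0 | 55.1 | 20.4 |

(standard deviation of a reading: 0.5 percentage points)

- amounts and yields of target count crystals too
- given per volume of solution although it is solid: crystals
- the analysis behind the earlier runs scatters by 0.5 percentage points, standard deviation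
- steps under discussion: electrophile + nucleophile -> acid set free + target; nucleophile + acid set free <-> protonated nucleophile; nucleophile + target -> over-reaction product; crystals <-> target

- part of the electrophile that has reacted at the end, Thursday's
- part of the electrophile that has reacted at the end, Monday's
- what raising the concentration of nucleophile from its lowest to its highest value here does to the part of the electrophile that has reacted (changes below 5 percentage points count as none) (it falls / it rises / no change)

N stands in both rates, so it cancels from their ratio:

R = a·A/(b·T) = A/(S·T), with S = b/a

Taking the target as dissolved, alder's target stays at 20.5% to 20.6% from 40.0 min to 60.0 min, which is within the scatter. R is therefore about one there, and alder's last reading gives the selectivity factor S, the over-reaction's rate constant over the first step's: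

S = 54.7%/20.6% = 2.66

Elm, a separate flask, gives R = 1.02 at 60.0 min, with 44.9% of its electrophile reacted. Thursday's is charged almost like elm, so this reckoning expects R near one at its end and about that conversion. Monday's, with more nucleophile, should pass the crossing and react further.

The forecast gives 44.2% (43% to 45.5%) for Thursday's and 54% (51% to 57.5%) for Monday's, with the trend it rises. Its ground: “each electrophile reacted costs two nucleophile (one as base), and each over-reaction costs one more”.

The flask gives 43.8% for Thursday's and 54.0% for Monday's; the trend is it rises, by 10 percentage points.

    electrophile + nucleophile → acid set free + target (k = 0.0390 /M/min)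
    nucleophile + acid set free ⇌ protonated nucleophile, settled at all times (K = 840 /M)
    nucleophile + target → over-reaction product (k = 0.110 /M/min)
    crystals ⇌ target, rate k4*(cs4 - [target]) while solid is left; crystals form when [target] > cs4 (solubility = 0.330 M, k = 4.50 /min)

In Thursday's, nucleophile use by the first step over use by the over-reaction comes down from 1.8 at 0.190 h to 0.99 at 1.00 h. Monday's end amounts give R = 0.906, below one, and its target slips from 20.0% at 0.500 h to 19.1% at 1.00 h.

(All runs are simulated from invented constants; noise was put on by code.)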